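Plan
1. Numbering: C1 is the allyl-bearing bridgehead, C2=C3(OMe) the enol ether, C4 the enone carbonyl, C5 the second bridgehead, C6 the aryl carbon, C7 the methyl carbon and C8 the bridging carbonyl. Enabling feature: in the cyclopentanone ring C8–C1–C7–C6–C5, carbonyl C8 is flanked by quaternary C1, so C1–C7 can be read as a bond that has moved over from C8; undoing the shift gives a cyclobutanol (C8, C5, C6, C7) cis-fused to a cyclohexene (C8, C1, C2, C3, C4, C5).
2. Cuts in retrosynthetic order: O–CH3 and C3–O (diosphenol from the C4 ketone); C1–C7, returned to C8–C7 (semipinacol); C1–C8 (alkenyl iodide onto the cyclobutanone); C5–C6 and C7–C8 ([2+2]); C1=C2 (iodo-Wittig).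
3. Forward: a glutarate supplies the chain C8–C5–C4–C3–C2 and olefination adds C1 with the allyl group. The four-membered ring is made next, then the six-membered ring, then the four-to-five expansion to the bicyclo[3.2.1]octane, and finally oxidation at C4 and C3.
4. Stereochemistry: a C2-symmetric pyrrolidine sets C6 in the keteniminium cycloaddition. C5 and C7 follow by equilibration to the all-trans cyclobutanone, the tether sets C8 (cis fusion), and the suprafacial shift sets C1 with retention at C7.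
5. C4 travels as a bought-in silyl ether stereocentre, not as a ketone or ketal, because a carbonyl or oxocarbenium ion β to the cyclobutanol would open C8–C5 by retro-aldol in acid. This centre also turns any facial leakage at C6 into separable diastereomers, and oxidation erases it.

Key step: step 8

Assumption on induction: the (2S,5S) auxiliary is taken to favour the (6R) ring series; if the sense is the opposite, the equally available (2R,5R) amine is used and nothing else changes.
Assumption on supply: 1 is taken as a purchasable statin side-chain intermediate.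

Step 1
Reactants: 1 (3R)-3-(tert-butyldimethylsilyloxy)pentanedioic acid 1-methyl ester; 2 (2S,5S)-2,5-dimethylpyrrolidine
Product: 4 methyl (3R)-3-(tert-butyldimethylsilyloxy)-5-[(2S,5S)-2,5-dimethylpyrrolidin-1-yl]-5-oxopentanoate, via acid chloride 3 (not isolated)
Conditions: 1-chloro-N,N,2-trimethylprop-1-en-1-amine, CH2Cl2, 0 °C; then 2, pyridine, 0 °C to rt
Reagents that add atoms: none
Why: The α-chloroenamine forms the acid chloride under neutral conditions that spare the silyl ether, and the hindered secondary amine is then acylated (amide formation via acid chloride) without touching a stereocentre.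

Step 2
Reactants: 4 methyl (3R)-3-(tert-butyldimethylsilyloxy)-5-[(2S,5S)-2,5-dimethylpyrrolidin-1-yl]-5-oxopentanoate
Product: 5 (3S)-3-(tert-butyldimethylsilyloxy)-1-[(2S,5S)-2,5-dimethylpyrrolidin-1-yl]-5-hydroxypentan-1-one
Conditions: LiBH4, THF, MeOH (1 equiv), 0 °C to rt
Reagents that add atoms: none
Why: Chemoselective borohydride reduction, since LiBH4 reduces esters but leaves tertiary amides and silyl ethers alone (the descriptor changes only through ligand ranking).

Step 3
Reactants: 5 (3S)-3-(tert-butyldimethylsilyloxy)-1-[(2S,5S)-2,5-dimethylpyrrolidin-1-yl]-5-hydroxypentan-1-one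
Product: 6 (3S)-3-(tert-butyldimethylsilyloxy)-5-[(2S,5S)-2,5-dimethylpyrrolidin-1-yl]-5-oxopentanal
Conditions: Dess–Martin periodinane, CH2Cl2, 0 °C to rt
Reagents that add atoms: none
Why: Dess–Martin oxidation stops at the aldehyde under near-neutral conditions, which avoids β-elimination of the silyloxy group.

Step 4
Reactants: 6 (3S)-3-(tert-butyldimethylsilyloxy)-5-[(2S,5S)-2,5-dimethylpyrrolidin-1-yl]-5-oxopentanal; 7 but-3-en-1-yltriphenylphosphonium bromide
Product: 11 (3S,5Z)-3-(tert-butyldimethylsilyloxy)-1-[(2S,5S)-2,5-dimethylpyrrolidin-1-yl]-6-iodonona-5,8-dien-1-one, via butenylidene ylide 8 (not isolated), via iodophosphonium iodide 9 (not isolated), via iodo ylide 10 (not isolated)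
Conditions: 7, n-BuLi, THF, 0 °C; I2, −78 °C; NaN(SiMe3)2, −20 °C; then 6, −78 to −20 °C
Reagents that add atoms: iodine, II
Why: Stork–Zhao-type α-iodo Wittig olefination, in which the non-stabilised iodo ylide reacts under kinetic control and places iodine cis to the chain, giving the (Z)-geometry (C3 and the future C8 cis on C1=C2) that the ring closure needs.

Step 5
Reactants: 11 (3S,5Z)-3-(tert-butyldimethylsilyloxy)-1-[(2S,5S)-2,5-dimethylpyrrolidin-1-yl]-6-iodonona-5,8-dien-1-one; 12 (E)-methylisoeugenol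
Product: 15 (3R,4R)-2-[(1S,3Z)-1-(tert-butyldimethylsilyloxy)-4-iodohepta-3,6-dien-1-yl]-3-(3,4-dimethoxyphenyl)-4-methylcyclobutan-1-one as both epimers at ring C2 (route C5), via keteniminium triflate 13 (not isolated), via cyclobutaniminium triflate 14 (not isolated)
Conditions: Tf2O, 2,4,6-collidine, 12 (3 equiv), CH2Cl2, −20 °C to reflux; then H2O, NaHCO3, CH2Cl2–H2O, 40 °C
Reagents that add atoms: water, O
Why: Keteniminium–alkene [2+2] cycloaddition, in which electrophilic C8 bonds to the methyl-bearing alkene carbon C7 so that charge develops at benzylic C6, C6 closes onto C5, and the C2-symmetric pyrrolidine differentiates the alkene faces and so sets C6, the only ring centre that cannot be corrected later.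

Step 6
Reactants: 15 cyclobutanone as C5 epimers
Product: 16 (2R,3R,4R)-2-[(1S,3Z)-1-(tert-butyldimethylsilyloxy)-4-iodohepta-3,6-dien-1-yl]-3-(3,4-dimethoxyphenyl)-4-methylcyclobutan-1-one (all-trans)
Conditions: DBU (10 mol %), CH2Cl2, 0 °C to rt; chromatography
Reagents that add atoms: none
Why: Base-catalysed enolisation equilibrates the two α-centres C5 and C7 against the fixed benzylic C6, the all-trans arrangement is the thermodynamic minimum of a 2,3,4-trisubstituted cyclobutanone, and any (6S) material is a diastereomer that is removed here.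

Step 7
Reactants: 16 all-trans iodo dienyl cyclobutanone
Product: 18 (1S,5S,6R,7R,8R)-2-allyl-5-(tert-butyldimethylsilyloxy)-7-(3,4-dimethoxyphenyl)-8-methylbicyclo[4.2.0]oct-2-en-1-ol (cis-fused; locants 1 to 8 are route atoms C8 C1 C2 C3 C4 C5 C6 C7), via alkenylchromium dichloride 17 (not isolated)
Conditions: CrCl2 (6 equiv), NiCl2 (2 mol %), DMF, rt; aqueous work-up
Reagents that add atoms: none
Why: Intramolecular Nozaki–Hiyama–Kishi reaction, in which zerovalent nickel inserts into C–I with retention, transmetalation to trivalent chromium gives a chemoselective alkenyl nucleophile for the strain-activated ketone, and the three-atom tether (C4, C3, C2) lets it reach only the carbonyl face syn to the C5 side chain, which sets C8 and the cis fusion.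

Step 8
Reactants: 18 (1S,5S,6R,7R,8R)-2-allyl-5-(tert-butyldimethylsilyloxy)-7-(3,4-dimethoxyphenyl)-8-methylbicyclo[4.2.0]oct-2-en-1-ol
Product: 19 (1S,4S,5R,6R,7R)-1-allyl-4-(tert-butyldimethylsilyloxy)-6-(3,4-dimethoxyphenyl)-7-methylbicyclo[3.2.1]octan-8-one (aryl exo = syn to C8; methyl endo; silyloxy anti to the C6–C7 bridge)
Conditions: Tf2NH (20 mol %), CH2Cl2, −40 to 0 °C
Reagents that add atoms: none
Why: The acid protonates the trisubstituted C1=C2 bond at C2 (the monosubstituted allyl alkene is far less basic), and as charge builds at C1 the strained C8–C7 σ-bond shifts to C1 while the C8 hydroxyl collapses to the ketone, which is the acid-promoted semipinacol ring expansion known for 1-alkenylcyclobutanols and for bicyclo[4.2.0]octan-1-ols with a cationic neighbour. The five-membered ring C8–C1–C7–C6–C5 arises by four-to-five ring expansion through a 1,2-alkyl shift and not by cyclisation, and the retained six-membered ring C1–C2–C3–C4–C5–C8 thereby becomes the second ring of the bicyclo[3.2.1]octane. The only new stereocentre, quaternary C1, is dictated by the cis fusion, because C7 can only slide suprafacially over the cyclohexene face on which it already sits, and it migrates with retention, so C5, C6 and C7 are carried over unchanged. The step needs C7 to migrate in preference to C5: C8–C5 is an endocyclic bond of the ring that holds the cation and lies near the nodal plane of the empty orbital, whereas the exocyclic C8–C7 bond can stand parallel to it, and methyl-bearing C7 is also the more electron-rich terminus than C5, which adjoins the C4–O bond. The aryl group lies on the cyclobutane face opposite to C1, so Friedel–Crafts capture is geometrically excluded, and with C4 as a silyl ether no carbonyl or oxocarbenium ion β to the carbinol can trigger retro-aldol opening of C8–C5. A catalytic acid with a non-nucleophilic, non-basic counterion at low temperature is chosen so that the shift outruns proton loss towards the conjugated diene and ionisation of the allylic alcohol.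

Step 9
Reactants: 19 (1S,4S,5R,6R,7R)-1-allyl-4-(tert-butyldimethylsilyloxy)-6-(3,4-dimethoxyphenyl)-7-methylbicyclo[3.2.1]octan-8-one
Product: 20 (1S,4S,5R,6R,7R)-1-allyl-6-(3,4-dimethoxyphenyl)-4-hydroxy-7-methylbicyclo[3.2.1]octan-8-one
Conditions: HF·pyridine, THF, 0 °C to rt
Reagents that add atoms: none
Why: Fluoride-driven silyl ether cleavage in a mildly acidic medium avoids the base-induced retro-aldol of the resulting β-hydroxy ketone.

Step 10
Reactants: 20 (1S,4S,5R,6R,7R)-1-allyl-6-(3,4-dimethoxyphenyl)-4-hydroxy-7-methylbicyclo[3.2.1]octan-8-one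
Product: 21 (1S,5R,6R,7R)-1-allyl-6-(3,4-dimethoxyphenyl)-7-methylbicyclo[3.2.1]octane-4,8-dione
Conditions: Dess–Martin periodinane, CH2Cl2, rt
Reagents that add atoms: none
Why: Dess–Martin oxidation erases the auxiliary C4 centre without a nucleophile or base, and C5 cannot epimerise because a bridgehead enol would violate Bredt's rule.

Step 11
Reactants: 21 (1S,5R,6R,7R)-1-allyl-6-(3,4-dimethoxyphenyl)-7-methylbicyclo[3.2.1]octane-4,8-dione
Product: 23 (1R,3S,5S,6R,7R)-1-allyl-6-(3,4-dimethoxyphenyl)-3-hydroxy-7-methylbicyclo[3.2.1]octane-4,8-dione, via potassium enolate 22 (not isolated)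
Conditions: KN(SiMe3)2, THF, −78 °C; 2-(benzenesulfonyl)-3-phenyloxaziridine, −78 °C; AcOH
Reagents that add atoms: 2-(benzenesulfonyl)-3-phenyloxaziridine, O=S(=O)(c1ccccc1)N1OC1c1ccccc1
Why: Davis oxidation, in which C3 is the only enolisable position (C1 is quaternary, C5 a bridgehead), a non-nucleophilic base spares the non-enolisable β-diketone from retro-Claisen cleavage, and oxygen should arrive on the face syn to C8 and away from the endo methyl, at a centre that the next step removes.

Step 12
Reactants: 23 (1R,3S,5S,6R,7R)-1-allyl-6-(3,4-dimethoxyphenyl)-3-hydroxy-7-methylbicyclo[3.2.1]octane-4,8-dione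
Product: 25 (1S,5S,6R,7R)-1-allyl-6-(3,4-dimethoxyphenyl)-3-hydroxy-7-methylbicyclo[3.2.1]oct-2-ene-4,8-dione (diosphenol), via 3,4,8-trione 24 (not isolated)
Conditions: Dess–Martin periodinane, CH2Cl2, rt
Reagents that add atoms: none
Why: Acyloin oxidation gives the 1,2-diketone, which can enolise only towards C2 because the alternative enol would place a double bond at bridgehead C5.

Step 13
Reactants: 25 (1S,5S,6R,7R)-1-allyl-6-(3,4-dimethoxyphenyl)-3-hydroxy-7-methylbicyclo[3.2.1]oct-2-ene-4,8-dione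
Product: 26 kadsurenin D = (1S,5S,6R,7R)-1-allyl-6-(3,4-dimethoxyphenyl)-3-methoxy-7-methylbicyclo[3.2.1]oct-2-ene-4,8-dione
Conditions: Me2SO4, K2CO3, acetone, rt
Reagents that add atoms: dimethyl sulfate, COS(=O)(=O)OC
Why: O-alkylation of the acidic diosphenol with a hard methylating agent and a weak, non-nucleophilic base gives the enol methyl ether without endangering the β-diketone.

Compound list
1 | (3R)-3-(tert-butyldimethylsilyloxy)pentanedioic acid 1-methyl ester | COC(=O)C[C@H](O[Si](C)(C)C(C)(C)C)CC(=O)O | starting material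
2 | (2S,5S)-2,5-dimethylpyrrolidine | C[C@H]1CC[C@H](C)N1 | starting material
3 | methyl (3S)-3-(tert-butyldimethylsilyloxy)-5-chloro-5-oxopentanoate | COC(=O)C[C@H](O[Si](C)(C)C(C)(C)C)CC(=O)Cl | intermediate
4 | methyl (3R)-3-(tert-butyldimethylsilyloxy)-5-[(2S,5S)-2,5-dimethylpyrrolidin-1-yl]-5-oxopentanoate | COC(=O)C[C@H](O[Si](C)(C)C(C)(C)C)CC(=O)N1[C@@H](C)CC[C@@H]1C | intermediate
5 | (3S)-3-(tert-butyldimethylsilyloxy)-1-[(2S,5S)-2,5-dimethylpyrrolidin-1-yl]-5-hydroxypentan-1-one | OCC[C@H](O[Si](C)(C)C(C)(C)C)CC(=O)N1[C@@H](C)CC[C@@H]1C | intermediate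
6 | (3S)-3-(tert-butyldimethylsilyloxy)-5-[(2S,5S)-2,5-dimethylpyrrolidin-1-yl]-5-oxopentanal | O=CC[C@H](O[Si](C)(C)C(C)(C)C)CC(=O)N1[C@@H](C)CC[C@@H]1C | intermediate
7 | but-3-en-1-yltriphenylphosphonium bromide | C=CCC[P+](c1ccccc1)(c1ccccc1)c1ccccc1.[Br-] | starting material
8 | but-3-en-1-ylidenetriphenylphosphorane | C=CCC=P(c1ccccc1)(c1ccccc1)c1ccccc1 | intermediate
9 | (1-iodobut-3-en-1-yl)triphenylphosphonium iodide | C=CCC(I)[P+](c1ccccc1)(c1ccccc1)c1ccccc1.[I-] | intermediate
10 | (1-iodobut-3-en-1-ylidene)triphenylphosphorane | C=CCC(I)=P(c1ccccc1)(c1ccccc1)c1ccccc1 | intermediate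
11 | (3S,5Z)-3-(tert-butyldimethylsilyloxy)-1-[(2S,5S)-2,5-dimethylpyrrolidin-1-yl]-6-iodonona-5,8-dien-1-one | C=CC/C(I)=C/C[C@H](O[Si](C)(C)C(C)(C)C)CC(=O)N1[C@@H](C)CC[C@@H]1C | intermediate
12 | (E)-methylisoeugenol, 1,2-dimethoxy-4-[(E)-prop-1-enyl]benzene | C/C=C/c1ccc(OC)c(OC)c1 | starting material
13 | keteniminium triflate derived from 11 (C5=C8=N+) | C=CC/C(I)=C/C[C@H](O[Si](C)(C)C(C)(C)C)C=C=[N+]1[C@@H](C)CC[C@@H]1C.[O-]S(=O)(=O)C(F)(F)F | intermediate
14 | cyclobutaniminium triflate, aryl and methyl trans, C5 not defined | C=CC/C(I)=C/C[C@H](O[Si](C)(C)C(C)(C)C)C1[C@H](c2ccc(OC)c(OC)c2)[C@@H](C)C1=[N+]3[C@@H](C)CC[C@@H]3C.[O-]S(=O)(=O)C(F)(F)F | intermediate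
15 | (3R,4R)-2-[(1S,3Z)-1-(tert-butyldimethylsilyloxy)-4-iodohepta-3,6-dien-1-yl]-3-(3,4-dimethoxyphenyl)-4-methylcyclobutan-1-one, both epimers at ring C2 | C=CC/C(I)=C/C[C@H](O[Si](C)(C)C(C)(C)C)C1[C@H](c2ccc(OC)c(OC)c2)[C@@H](C)C1=O | intermediate
16 | (2R,3R,4R)-2-[(1S,3Z)-1-(tert-butyldimethylsilyloxy)-4-iodohepta-3,6-dien-1-yl]-3-(3,4-dimethoxyphenyl)-4-methylcyclobutan-1-one, all-trans | C=CC/C(I)=C/C[C@H](O[Si](C)(C)C(C)(C)C)[C@H]1[C@H](c2ccc(OC)c(OC)c2)[C@@H](C)C1=O | intermediate
17 | alkenylchromium dichloride derived from 16 (trivalent chromium at C1) | C=CC/C([Cr](Cl)Cl)=C/C[C@H](O[Si](C)(C)C(C)(C)C)[C@H]1[C@H](c2ccc(OC)c(OC)c2)[C@@H](C)C1=O | intermediate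
18 | (1S,5S,6R,7R,8R)-2-allyl-5-(tert-butyldimethylsilyloxy)-7-(3,4-dimethoxyphenyl)-8-methylbicyclo[4.2.0]oct-2-en-1-ol, cis-fused | C=CCC1=CC[C@H](O[Si](C)(C)C(C)(C)C)[C@H]2[C@H](c3ccc(OC)c(OC)c3)[C@@H](C)[C@@]12O | intermediate
19 | (1S,4S,5R,6R,7R)-1-allyl-4-(tert-butyldimethylsilyloxy)-6-(3,4-dimethoxyphenyl)-7-methylbicyclo[3.2.1]octan-8-one | C=CC[C@]12CC[C@H](O[Si](C)(C)C(C)(C)C)[C@H](C1=O)[C@H](c1ccc(OC)c(OC)c1)[C@H]2C | intermediate
20 | (1S,4S,5R,6R,7R)-1-allyl-6-(3,4-dimethoxyphenyl)-4-hydroxy-7-methylbicyclo[3.2.1]octan-8-one | C=CC[C@]12CC[C@H](O)[C@H](C1=O)[C@H](c1ccc(OC)c(OC)c1)[C@H]2C | intermediate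
21 | (1S,5R,6R,7R)-1-allyl-6-(3,4-dimethoxyphenyl)-7-methylbicyclo[3.2.1]octane-4,8-dione | C=CC[C@]12CCC(=O)[C@H](C1=O)[C@H](c1ccc(OC)c(OC)c1)[C@H]2C | intermediate
22 | potassium C3=C4 enolate of 21 | C=CC[C@]12CC=C([O-])[C@H](C1=O)[C@H](c1ccc(OC)c(OC)c1)[C@H]2C.[K+] | intermediate
23 | (1R,3S,5S,6R,7R)-1-allyl-6-(3,4-dimethoxyphenyl)-3-hydroxy-7-methylbicyclo[3.2.1]octane-4,8-dione | C=CC[C@]12C[C@H](O)C(=O)[C@H](C1=O)[C@H](c1ccc(OC)c(OC)c1)[C@H]2C | intermediate
24 | 1-allyl-6-(3,4-dimethoxyphenyl)-7-methylbicyclo[3.2.1]octane-3,4,8-trione | C=CC[C@]12CC(=O)C(=O)[C@H](C1=O)[C@H](c1ccc(OC)c(OC)c1)[C@H]2C | intermediate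
25 | (1S,5S,6R,7R)-1-allyl-6-(3,4-dimethoxyphenyl)-3-hydroxy-7-methylbicyclo[3.2.1]oct-2-ene-4,8-dione | C=CC[C@]12C=C(O)C(=O)[C@H](C1=O)[C@H](c1ccc(OC)c(OC)c1)[C@H]2C | intermediate
26 | kadsurenin D, (1S,5S,6R,7R)-1-allyl-6-(3,4-dimethoxyphenyl)-3-methoxy-7-methylbicyclo[3.2.1]oct-2-ene-4,8-dione | C=CC[C@]12C=C(OC)C(=O)[C@H](C1=O)[C@H](c1ccc(OC)c(OC)c1)[C@H]2C | target

Total step count: 13. Longest linear sequence: 13 steps (from 1).

Steps most likely to fail

1. Step 8.
- What may go wrong: the tertiary allylic alcohol may ionise, or C1 may lose a proton towards the conjugated diene so that the allyl group drifts to a propenyl group. Either could compete with the shift, and the silyl ether could be lost too early.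
- Fallback (sets out from 18, returns at 21): the same C8-to-C1 shift of C7 is triggered from an epoxide instead of a proton.
- Hydroxyl-directed epoxidation (VO(acac)2, t-BuOOH, CH2Cl2, 0 °C) touches only the allylic-alcohol alkene. It delivers oxygen syn to the C8 hydroxyl, that is anti to C7, and gives the epoxy alcohol F1.
- BF3·OEt2 (CH2Cl2, −78 °C) opens the epoxide at tertiary C1 with antiperiplanar migration of C7 (epoxy alcohol semipinacol rearrangement) to the 2-hydroxy ketone F2.
- MsCl and Et3N give the mesylate F3, and HF·pyridine frees the C4 alcohol F4.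
- Dess–Martin oxidation gives the keto mesylate F5, which loses methanesulfonic acid with Et3N to the enone F6.
- Conjugate reduction with [(Ph3P)CuH]6 in toluene, which leaves isolated alkenes alone, gives 21.

2. Step 5.
- What may go wrong: the hindered keteniminium ion may add slowly, so that cationic oligomerisation of the electron-rich styrene and incomplete facial control take over.
- Fallback (sets out from 1, returns at 16): the auxiliary is given up and absolute control passes to the resident C4 centre.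
- Acid chloride 3 is capped with pyrrolidine to the amide ester F7. The operations of steps 2 to 4 then take it through the alcohol F8 and the aldehyde F9 to the iodo diene amide F10.
- Its unhindered keteniminium triflate F11 belongs to the most reactive members of the class. It should add 12 faster than the styrene is consumed otherwise, giving the cyclobutaniminium triflate F12 in both ring series.
- Hydrolysis with aqueous K2CO3 in THF also equilibrates C5 and C7. It gives 16 together with the ring-antipodal all-trans ketone F13. Both carry (S)-C4, so they are diastereomers that chromatography separates.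

3. Step 7.
- What may go wrong: the alkenylchromium species may add slowly to the doubly α-branched, enolisable ketone, so that protodemetalation wins.
- Fallback (sets out from 16, returns at 18): the nickel/chromium manifold is replaced by an anionic Parham-type cyclisation.
- With t-BuLi (2.1 equiv) in THF–Et2O–pentane at −100 °C, iodine–lithium exchange is faster than carbonyl addition or enolisation. The alkenyllithium F14 is trapped at once by the neighbouring ketone on the only face the tether allows.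

Further compounds
F1 | step 8 | epoxy alcohol, C1–C2 epoxide of 18 on the face of the C8 hydroxyl | C=CC[C@@]12O[C@@H]1C[C@H](O[Si](C)(C)C(C)(C)C)[C@H]1[C@H](c3ccc(OC)c(OC)c3)[C@@H](C)[C@@]21O
F2 | step 8 | 1-allyl-4-(tert-butyldimethylsilyloxy)-6-(3,4-dimethoxyphenyl)-2-hydroxy-7-methylbicyclo[3.2.1]octan-8-one, 2-OH anti to the C6–C7 bridge | C=CC[C@]12[C@H](O)C[C@H](O[Si](C)(C)C(C)(C)C)[C@H](C1=O)[C@H](c1ccc(OC)c(OC)c1)[C@H]2C
F3 | step 8 | 2-methanesulfonate of F2 | C=CC[C@]12[C@H](OS(C)(=O)=O)C[C@H](O[Si](C)(C)C(C)(C)C)[C@H](C1=O)[C@H](c1ccc(OC)c(OC)c1)[C@H]2C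
F4 | step 8 | 4-hydroxy 2-methanesulfonate | C=CC[C@]12[C@H](OS(C)(=O)=O)C[C@H](O)[C@H](C1=O)[C@H](c1ccc(OC)c(OC)c1)[C@H]2C
F5 | step 8 | 2-methanesulfonyloxy-4,8-dione | C=CC[C@]12[C@H](OS(C)(=O)=O)CC(=O)[C@H](C1=O)[C@H](c1ccc(OC)c(OC)c1)[C@H]2C
F6 | step 8 | 1-allyl-6-(3,4-dimethoxyphenyl)-7-methylbicyclo[3.2.1]oct-2-ene-4,8-dione | C=CC[C@]12C=CC(=O)[C@H](C1=O)[C@H](c1ccc(OC)c(OC)c1)[C@H]2C
F7 | step 5 | methyl (3R)-3-(tert-butyldimethylsilyloxy)-5-oxo-5-(pyrrolidin-1-yl)pentanoate | COC(=O)C[C@H](O[Si](C)(C)C(C)(C)C)CC(=O)N1CCCC1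
F8 | step 5 | (3S)-3-(tert-butyldimethylsilyloxy)-5-hydroxy-1-(pyrrolidin-1-yl)pentan-1-one | OCC[C@H](O[Si](C)(C)C(C)(C)C)CC(=O)N1CCCC1
F9 | step 5 | (3S)-3-(tert-butyldimethylsilyloxy)-5-oxo-5-(pyrrolidin-1-yl)pentanal | O=CC[C@H](O[Si](C)(C)C(C)(C)C)CC(=O)N1CCCC1
F10 | step 5 | (3S,5Z)-3-(tert-butyldimethylsilyloxy)-6-iodo-1-(pyrrolidin-1-yl)nona-5,8-dien-1-one | C=CC/C(I)=C/C[C@H](O[Si](C)(C)C(C)(C)C)CC(=O)N1CCCC1
F11 | step 5 | keteniminium triflate derived from F10 | C=CC/C(I)=C/C[C@H](O[Si](C)(C)C(C)(C)C)C=C=[N+]1CCCC1.[O-]S(=O)(=O)C(F)(F)F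
F12 | step 5 | cyclobutaniminium triflate, both ring series | C=CC/C(I)=C/C[C@H](O[Si](C)(C)C(C)(C)C)C1C(c2ccc(OC)c(OC)c2)C(C)C1=[N+]3CCCC3.[O-]S(=O)(=O)C(F)(F)F
F13 | step 5 | (2S,3S,4S)-ring, (1S)-side-chain diastereomer of 16 | C=CC/C(I)=C/C[C@H](O[Si](C)(C)C(C)(C)C)[C@@H]1[C@@H](c2ccc(OC)c(OC)c2)[C@H](C)C1=O
F14 | step 7 | alkenyllithium derived from 16 | C=CC/C([Li])=C/C[C@H](O[Si](C)(C)C(C)(C)C)[C@H]1[C@H](c2ccc(OC)c(OC)c2)[C@@H](C)C1=O
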